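# Euglobal G3 by a propargyl ether Claisen / oxa-6π cascade: synthesis proposal

**Compound numbers (fixed by the steps below).** 1 ethynyltrimethylsilane; 2 (+)-nopinone; 3 lithium (trimethylsilyl)acetylide; 4 silylalkynyl carbinol; 5 2-fluoro-4,6-dimethoxybenzaldehyde; 6 potassium alkoxide of 4; 7 silylated aryl ether; 8 ethynyl aryl ether (key precursor); 9 allenyl cyclohexadienone; 10 ortho-allenylphenol; 11 ortho-quinone methide dienone; 12 spirochromene; 13 spirochroman; 14 isovaleryl chloride; 15 acylated dimethyl ether; 16 monophenol; 17 euglobal G3.

Locants: the heterocycle and arene are numbered as a chroman (O1, C2, C3, C4, C4a, C5 to C8, C8a). The terpene half is numbered as a pinane (bridgeheads C1 and C5, CMe2 bridge C6, CH2 bridge C7). The spiro atom is C2 of both. In systematic names the chromene locants carry primes.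

## Analysis of the target

Euglobal G3 is a spiro compound in which C2 of a chroman is also C2 of a pinane (6,6-dimethylbicyclo[3.1.1]heptane). The benzene ring is a fully substituted phloroglucinol: O1 on C8a, free hydroxyls on C5 and C7, the 3-methylbutanoyl (isovaleryl) group on C6 between them, the formyl group on C8 next to O1, and the C4 methylene on C4a. All three stereocentres lie in the terpene half. The bridgeheads, pinane C1 (R) and C5 (S), are locked to each other by the cyclobutane. At the spiro carbon C2 (R), O1 sits on the face turned away from the C6 gem-dimethyl bridge and chroman C3 sits on the face under that bridge. The bridgeheads can be bought, but C2 is a fully substituted ether carbon next to a bridgehead and must be made with control of which face carries oxygen. The sensitive points are the aryl aldehyde, the strained four-membered ring, and the tertiary C2–O1 bond, whose ionisation next to the cyclobutane would start Wagner–Meerwein shifts. The chelated phenols are acidic and are best kept masked until the end. A second difficulty is regiochemical: two different acyl groups must go to C6 and C8 of a ring whose three oxygens activate both positions alike. The plan rests on one feature: the pyran ring is a 2,2-disubstituted 2H-chromene lacking only the C3=C4 double bond, and the C8 formyl group occupies one of the two carbons ortho to O1, so C4a is the only ortho carbon that can accept a migrating three-carbon chain.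

## Retrosynthetic reasoning

**17 to 15 (two O–CH3 bonds).** The free phenols are unmasked last, through monophenol 16. As methyl ethers the C5 and C7 oxygens survive the strong base, heat and Lewis acid of the earlier steps. In 15 both methoxy groups are ortho or para to a carbonyl group, which is what makes their nucleophilic cleavage easy. The forward step has to cleave two aryl methyl ethers without touching the aldehyde, the ketone or the acid-sensitive spiro ether.

**15 to 13 and 14 (C6–C(=O) bond).** The isovaleryl group is cut off at this stage because in 13 C6 is the only arene C–H. An acylation can go nowhere else, so the C6/C8 regiochemistry needs no control. Placing the ketone earlier would leave two open arene positions and would send an enolisable ketone through the thermal step. The forward reaction is an electrophilic substitution at a crowded carbon flanked by two methoxy groups, on a ring that carries a formyl group, under a Lewis acid mild enough to spare the C2–O1 bond.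

**13 to 12 (C3–C4 unsaturation).** Introducing a C3=C4 double bond in the retrosynthetic direction turns the chroman into a 2H-chromene, the retron of the aryl propargyl ether rearrangement. The forward step is a hydrogenation that must leave the aldehyde and the allylic C2–O1 bond alone. It also freezes the configuration at C2, since a chroman cannot undergo electrocyclic ring opening.

**12 to 8 (C4–C4a and O1–C2).** Both bonds of the pyran ring that end at the arene and at the spiro carbon are cut together, leading to the aryl ether 8 of a tertiary propargylic alcohol. Closing O1–C2 alone through a cation at pinane C2 would invite skeletal rearrangement. Joining the arene to a 2-methylenepinane in a [4+2] sense would reopen the question of which arene oxygen takes part. The sigmatropic route avoids both: the formyl group of 8 blocks one ortho carbon, so the chain can only arrive at C4a. The cascade runs through 9, 10 and 11, in which C2 is trigonal, so the configuration of C2 in 8 is irrelevant. The gain is one ring, two skeletal bonds and the spiro stereocentre in one operation. The forward reaction must close the ring with oxygen on the face away from the gem-dimethyl bridge, under kinetic control.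

**8 to 7 to 4 and 5 (aryl C8a–O1 bond, then C–Si).** A tertiary propargylic aryl ether cannot be made by substitution at the crowded pinane carbon, so the C–O bond is formed at the arene. The formyl group of 5 is needed at C8 anyway and serves as the activating group for displacement of the ortho fluoride by alkoxide 6. Silicon stays on the alkyne during this step so that no acetylide can form beside the aldehyde, and it is removed afterwards to give 8.

**4 to 2 and 1 (C2–C(sp) bond).** The carbinol is cut into ketone 2, which supplies both bridgehead stereocentres from the chiral pool, and acetylide 3, made from 1. The forward addition only has to be a clean 1,2-addition to a hindered, enolisable ketone, because its facial outcome is erased in the key step.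

## Alternatives that were turned down

**Alternative 1:** The benzene ring is disconnected at C5–C6. A1, the 5,7-dihydroxy-6-isovaleryl spirochroman lacking only the C8 formyl group, is traced to A2, a spiro-fused 3,4-dihydropyrano[4,3-b]pyran-5-one whose pyranone carbon next to the ring oxygen carries a 4-methyl-2-oxopentyl chain.
- Forward key step: a magnesium alkoxide opens the lactone of A2 to a chelated triketo ester. The methylene between the two ketones then attacks the ester carbon (Claisen condensation), and enolisation of the new six-membered ring gives the arene of A1. Formylation at C8, the one open position, would finish the synthesis.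
- For: the isovaleryl group arrives with the ring, no phenol protection is needed, and neither an acylation of a formyl-bearing arene nor an ether cleavage is required. On these three points it is stronger than the chosen route.
- Against: the spiro carbon of A2, with O1 on the correct face, must be built into the pyranone before the ring transformation, so the stereochemical problem is only moved upstream into a less familiar setting. The open triketo ester has other ways to close (aldol onto the side-chain ketone, return to a pyranone). Preparation of A2, recyclisation and formylation together exceed seven steps.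
- In its place, the chosen route makes ring and stereocentre in one operation from an ether three steps away from catalogue compounds.

**Alternative 2:** C2–C3 and O1–C2 are cut, with a carbonyl at C4 as the enabling group. The spiro chroman-4-one A3 is traced to ketone 2 and the ortho-hydroxyacetophenone A4, which already carries the isovaleryl group and two benzyl ethers.
- Forward key step: a secondary amine mediates crossed aldol condensation between the acetyl methyl of A4 and the carbonyl of 2, giving an enone (C2=C3). The free phenol then adds in conjugate fashion to close the pyranone ring of A3.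
- For: 2 is used directly, the ring forms in one pot under mild conditions with no step at 140 °C, and the acyl group is already in place. In convergence and mildness it is stronger than the chosen route.
- Against: the C4 carbonyl must be reduced to CH2 in the presence of the second aryl ketone at C6, which costs differentiation steps. Condensation at the hindered, easily enolised carbonyl of 2 with a di-ortho-substituted acetophenone should be slow. The conjugate addition that sets C2 is reversible, so the spiro configuration falls under thermodynamic control, and the slimmer oxygen may well prefer the crowded face, opposite to the target. A4 itself needs a regiocontrolled multistep preparation, and debenzylation and C8 formylation still follow A3.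
- In its place, the chosen route leaves a C3=C4 alkene as the only excess functionality, removed by one hydrogenation, and sets C2 kinetically from the open face.

**Alternative 3:** The arene is cut at C7–C8 and C5–C6 in a [4+2] sense. A5, the 7-ethoxy-5-hydroxy-6-isovaleryl spirochroman, is traced to the silyl ketene acetal diene A7, made from the spiro 2-methyl-dihydropyran-3-carboxylate A6, and the push-pull ynone A8.
- Forward key step: the exocyclic methylene terminus of A7 bonds to the ethoxy-bearing alkyne carbon of A8 and the ketene acetal carbon to the acyl-bearing carbon. Loss of the acetal methoxy group and of silicon aromatises the new ring to A5.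
- For: the matched polarity of diene and ynone fixes the regiochemistry, the acyl group is in place, and the C5 and C7 oxygens come out differentiated. In regiocontrol on the arene it is stronger than a late acylation.
- Against: A6 with its spiro centre has to be made first, which again only moves the stereochemical problem. The diene terminus that becomes C5 is fully substituted, so the second bond should form slowly and open-chain Michael adducts may compete. A8 is a sensitive dienophile. C8 formylation and ethyl ether cleavage remain after A5, and the sequence is longer.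
- In its place, the chosen route buys the arene, gets its regiocontrol for free because C6 is the last open position, and spends its risk on a single thermal step.

Key step: step 4

Remark: compounds 1, 2, 5 and 14 are taken as catalogue items. The target is planned exactly as its SMILES reads, with O1 on the pinane face opposite the CMe2 bridge (1R,2R,5S).

## Route

**Step 1**
Reactants: 1 ethynyltrimethylsilane; 2 (+)-nopinone, (1R,5S)-6,6-dimethylbicyclo[3.1.1]heptan-2-one
Product: 4 (1R,2R,5S)-6,6-dimethyl-2-[(trimethylsilyl)ethynyl]bicyclo[3.1.1]heptan-2-ol (OH syn to the CMe2 bridge), via lithium (trimethylsilyl)acetylide 3 (not isolated)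
Conditions: n-BuLi, THF, −78 °C; then 2, −78 → 0 °C; aq NH4Cl
Reagents that add atoms: none
Why: Acetylide 1,2-addition to a ketone: 3 approaches C2 of 2 from the side of the C7 methylene bridge because the inward methyl of the C6 bridge covers the other face, so the hydroxyl ends up syn to the CMe2 bridge (2R); the weakly basic acetylide at −78 °C keeps enolisation of 2 in check, and the C2 configuration is in any case erased in step 4.

**Step 2**
Reactants: 4 (1R,2R,5S)-6,6-dimethyl-2-[(trimethylsilyl)ethynyl]bicyclo[3.1.1]heptan-2-ol; 5 2-fluoro-4,6-dimethoxybenzaldehyde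
Product: 7 2-{[(1R,2R,5S)-6,6-dimethyl-2-[(trimethylsilyl)ethynyl]bicyclo[3.1.1]heptan-2-yl]oxy}-4,6-dimethoxybenzaldehyde, via potassium alkoxide 6 (not isolated)
Conditions: KH, THF, 0 °C; then 5, 0 °C → rt
Reagents that add atoms: none
Why: Nucleophilic aromatic substitution by addition–elimination: the C–F carbon is ortho to the formyl group, which takes up the charge of the Meisenheimer adduct, and both methoxy groups are meta to that carbon; KF precipitates from THF and so should not attack the alkynylsilane. The new bond is made at the arene, so C2 keeps its configuration.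

**Step 3**
Reactants: 7 2-{[(1R,2R,5S)-6,6-dimethyl-2-[(trimethylsilyl)ethynyl]bicyclo[3.1.1]heptan-2-yl]oxy}-4,6-dimethoxybenzaldehyde
Product: 8 2-{[(1R,2R,5S)-2-ethynyl-6,6-dimethylbicyclo[3.1.1]heptan-2-yl]oxy}-4,6-dimethoxybenzaldehyde
Conditions: K2CO3, MeOH, rt
Reagents that add atoms: none
Why: Base-catalysed methanolysis of the C(sp)–Si bond (protodesilylation); the aryl ether, the aldehyde and the tertiary centre are inert to K2CO3 in MeOH at room temperature.

**Step 4**
Reactants: 8 2-{[(1R,2R,5S)-2-ethynyl-6,6-dimethylbicyclo[3.1.1]heptan-2-yl]oxy}-4,6-dimethoxybenzaldehyde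
Product: 12 (1R,2R,5S)-5',7'-dimethoxy-6,6-dimethylspiro[bicyclo[3.1.1]heptane-2,2'-chromene]-8'-carbaldehyde (O1' anti to the CMe2 bridge), via allenyl cyclohexadienone 9 (not isolated), via ortho-allenylphenol 10 (not isolated), via ortho-quinone methide dienone 11 (not isolated)
Conditions: o-xylene (degassed), BHT (cat.), 140–145 °C, sealed tube, stopped at full conversion of 8
Reagents that add atoms: none
Why: Aryl propargyl ether Claisen cascade, the closest known reaction type being the thermal conversion of aryl 1,1-disubstituted propargyl ethers into 2,2-disubstituted 2H-chromenes. A [3,3] shift breaks O1'–C2 and joins the alkyne terminus to C4a', the only unsubstituted carbon ortho to the ether oxygen (the other carries the formyl group, and a shift onto it is reversible and unproductive), giving 9, which enolises to 10. A [1,5]-hydrogen shift from the phenolic O–H to the central allene carbon then gives the Z-dienone 11. Thermal disrotatory oxa-6π electrocyclisation of 11 forms O1'–C2 and closes the six-membered pyran ring. C2 is trigonal in 10 and 11, so its configuration in 8 is erased and the stereocentre is set anew in the ring closure. The controlling element is the C6 gem-dimethyl bridge of the pinane, whose inward methyl covers one face of C2 as it does in additions to 2-methylenepinanes, so oxygen should bond from the C7 side and end up anti to the bridge (2R). The step therefore needs regioselectivity, secured by the formyl block, and kinetic facial selectivity, secured by the bridge. Because 12 can reopen to 11 on prolonged heating, heating is stopped at full conversion and the crude product is hydrogenated at once.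

**Step 5**
Reactants: 12 (1R,2R,5S)-5',7'-dimethoxy-6,6-dimethylspiro[bicyclo[3.1.1]heptane-2,2'-chromene]-8'-carbaldehyde
Product: 13 (1R,2R,5S)-5',7'-dimethoxy-6,6-dimethyl-3',4'-dihydrospiro[bicyclo[3.1.1]heptane-2,2'-chromene]-8'-carbaldehyde
Conditions: H2 (1–3 atm), RhCl(PPh3)3 (cat.), PhH/EtOH, rt
Reagents that add atoms: none
Why: Homogeneous hydrogenation with RhCl(PPh3)3 should reduce the cis-disubstituted styrenic C3'=C4' bond without reducing the aryl aldehyde or hydrogenolysing the allylic C2–O1' bond, and decarbonylation by the rhodium complex is slow at room temperature; no stereocentre is formed, and saturation removes the retro-6π pathway, so C2 is locked from here on.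

**Step 6**
Reactants: 13 (1R,2R,5S)-5',7'-dimethoxy-6,6-dimethyl-3',4'-dihydrospiro[bicyclo[3.1.1]heptane-2,2'-chromene]-8'-carbaldehyde; 14 isovaleryl chloride (3-methylbutanoyl chloride)
Product: 15 (1R,2R,5S)-5',7'-dimethoxy-6,6-dimethyl-6'-(3-methylbutanoyl)-3',4'-dihydrospiro[bicyclo[3.1.1]heptane-2,2'-chromene]-8'-carbaldehyde
Conditions: TiCl4, CH2Cl2, −20 → 0 °C
Reagents that add atoms: none
Why: Friedel–Crafts acylation: C6' is the only arene C–H, ortho to both methoxy groups and para to O1', so the acylium ion from 14 and TiCl4 can attack nowhere else; the analogy is the second Rieche formylation of formylated trialkoxybenzenes under the same Lewis acid, and the low temperature protects the tertiary C2–O1' bond from ionisation.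

**Step 7**
Reactants: 15 (1R,2R,5S)-5',7'-dimethoxy-6,6-dimethyl-6'-(3-methylbutanoyl)-3',4'-dihydrospiro[bicyclo[3.1.1]heptane-2,2'-chromene]-8'-carbaldehyde
Product: 17 euglobal G3, (1R,2R,5S)-5',7'-dihydroxy-6,6-dimethyl-6'-(3-methylbutanoyl)-3',4'-dihydrospiro[bicyclo[3.1.1]heptane-2,2'-chromene]-8'-carbaldehyde, via 7'-hydroxy-5'-methoxy monophenol 16 (not isolated)
Conditions: NaSEt, DMF, 110 °C; then aq HCl
Reagents that add atoms: none
Why: Nucleophilic demethylation (SN2 attack of thiolate at the methyl carbon): both methoxy groups are ortho or para to carbonyl groups, so the departing phenoxides are stabilised, the doubly flanked C7' ether being expected to go first; the non-acidic conditions leave the tertiary spiro ether, the cyclobutane and all three stereocentres untouched, and acidification returns the chelated diphenol.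

## Compound list

1 | ethynyltrimethylsilane | C#C[Si](C)(C)C | starting material
2 | (+)-nopinone, (1R,5S)-6,6-dimethylbicyclo[3.1.1]heptan-2-one | O=C1CC[C@H]2C[C@@H]1C2(C)C | starting material
3 | lithium (trimethylsilyl)acetylide | [Li]C#C[Si](C)(C)C | intermediate
4 | (1R,2R,5S)-6,6-dimethyl-2-[(trimethylsilyl)ethynyl]bicyclo[3.1.1]heptan-2-ol, OH syn to the CMe2 bridge | O[C@]1(C#C[Si](C)(C)C)CC[C@H]2C[C@@H]1C2(C)C | intermediate
5 | 2-fluoro-4,6-dimethoxybenzaldehyde | COc1cc(OC)c(C=O)c(F)c1 | starting material
6 | potassium (1R,2R,5S)-6,6-dimethyl-2-[(trimethylsilyl)ethynyl]bicyclo[3.1.1]heptan-2-olate | [K+].[O-][C@]1(C#C[Si](C)(C)C)CC[C@H]2C[C@@H]1C2(C)C | intermediate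
7 | 2-{[(1R,2R,5S)-6,6-dimethyl-2-[(trimethylsilyl)ethynyl]bicyclo[3.1.1]heptan-2-yl]oxy}-4,6-dimethoxybenzaldehyde | O=Cc1c(OC)cc(OC)cc1O[C@]1(C#C[Si](C)(C)C)CC[C@H]2C[C@@H]1C2(C)C | intermediate
8 | 2-{[(1R,2R,5S)-2-ethynyl-6,6-dimethylbicyclo[3.1.1]heptan-2-yl]oxy}-4,6-dimethoxybenzaldehyde, aryl oxygen syn to the CMe2 bridge | O=Cc1c(OC)cc(OC)cc1O[C@]1(C#C)CC[C@H]2C[C@@H]1C2(C)C | intermediate
9 | 6-{2-[(1R,5S)-6,6-dimethylbicyclo[3.1.1]heptan-2-ylidene]ethenyl}-2-formyl-3,5-dimethoxycyclohexa-2,4-dien-1-one, mixture at ring C6 and the allene axis | O=CC1=C(OC)C=C(OC)C(C=C=C2CC[C@H]3C[C@@H]2C3(C)C)C1=O | intermediate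
10 | 3-{2-[(1R,5S)-6,6-dimethylbicyclo[3.1.1]heptan-2-ylidene]ethenyl}-2-hydroxy-4,6-dimethoxybenzaldehyde, allene axis undefined | O=Cc1c(O)c(C=C=C2CC[C@H]3C[C@@H]2C3(C)C)c(OC)cc1OC | intermediate
11 | (6Z)-6-{2-[(1R,5S)-6,6-dimethylbicyclo[3.1.1]heptan-2-ylidene]ethylidene}-2-formyl-3,5-dimethoxycyclohexa-2,4-dien-1-one, pinanylidene C=C geometry undefined | O=CC1=C(OC)C=C(OC)/C(=C/C=C2CC[C@H]3C[C@@H]2C3(C)C)C1=O | intermediate
12 | (1R,2R,5S)-5',7'-dimethoxy-6,6-dimethylspiro[bicyclo[3.1.1]heptane-2,2'-chromene]-8'-carbaldehyde, O1' anti to the CMe2 bridge | COc1cc(OC)c(C=O)c2c1C=C[C@@]1(CC[C@H]3C[C@@H]1C3(C)C)O2 | intermediate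
13 | (1R,2R,5S)-5',7'-dimethoxy-6,6-dimethyl-3',4'-dihydrospiro[bicyclo[3.1.1]heptane-2,2'-chromene]-8'-carbaldehyde | COc1cc(OC)c(C=O)c2c1CC[C@@]1(CC[C@H]3C[C@@H]1C3(C)C)O2 | intermediate
14 | isovaleryl chloride (3-methylbutanoyl chloride) | CC(C)CC(=O)Cl | starting material
15 | (1R,2R,5S)-5',7'-dimethoxy-6,6-dimethyl-6'-(3-methylbutanoyl)-3',4'-dihydrospiro[bicyclo[3.1.1]heptane-2,2'-chromene]-8'-carbaldehyde | CC(C)CC(=O)c1c(OC)c(C=O)c2c(c1OC)CC[C@@]1(CC[C@H]3C[C@@H]1C3(C)C)O2 | intermediate
16 | (1R,2R,5S)-7'-hydroxy-5'-methoxy-6,6-dimethyl-6'-(3-methylbutanoyl)-3',4'-dihydrospiro[bicyclo[3.1.1]heptane-2,2'-chromene]-8'-carbaldehyde, present as its sodium phenoxide | CC(C)CC(=O)c1c(O)c(C=O)c2c(c1OC)CC[C@@]1(CC[C@H]3C[C@@H]1C3(C)C)O2 | intermediate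
17 | euglobal G3, (1R,2R,5S)-5',7'-dihydroxy-6,6-dimethyl-6'-(3-methylbutanoyl)-3',4'-dihydrospiro[bicyclo[3.1.1]heptane-2,2'-chromene]-8'-carbaldehyde | CC(C)CC(=O)c1c(O)c(C=O)c2c(c1O)CC[C@@]1(CC[C@H]3C[C@@H]1C3(C)C)O2 | target

## Step count and least certain steps

Total: 7 steps. Longest linear sequence: 7 steps (2 to 17; compounds 1, 5 and 14 enter as bought).

**Step 4 (key step).**
- What may go wrong: the facial discrimination in the oxa-6π closure may be insufficient. On continued heating, 12 can also reopen to 11 and reclose, which would drift the product toward the thermodynamic mixture of C2 epimers. That mixture cannot be assumed to favour 12, because the slimmer oxygen should tolerate the position under the CMe2 bridge better than C3' does. A [1,7]-hydrogen shift in 11, from an allylic pinane C–H to the carbonyl oxygen, could divert material to a dienyl phenol.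
- Fallback: a stereoretentive route in which C2 is never trigonal after the ether is made. It sets out from 4. K2CO3 in MeOH removes silicon to give (1R,2R,5S)-2-ethynyl-6,6-dimethylbicyclo[3.1.1]heptan-2-ol F1. (CF3CO)2O and DBU in MeCN at −5 °C convert it into (1R,2R,5S)-2-ethynyl-6,6-dimethylbicyclo[3.1.1]heptan-2-yl trifluoroacetate F2. In the same medium, CuCl2 (cat.) and commercial 2-hydroxy-4,6-dimethoxybenzaldehyde effect the known copper-catalysed propargylic etherification. The phenol attacks the copper allenylidene at pinane C2 from the open face, so the product is the C2 epimer of 8 with oxygen anti to the CMe2 bridge, 2-{[(1R,2S,5S)-2-ethynyl-6,6-dimethylbicyclo[3.1.1]heptan-2-yl]oxy}-4,6-dimethoxybenzaldehyde F3. Ph3PAuNTf2 (cat.) in CH2Cl2 at room temperature then closes the ring by 6-endo hydroarylation at the only free ortho carbon, leaving C2 untouched, and the route is rejoined at 12.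

**Step 2.**
- What may go wrong: substitution by the crowded tertiary alkoxide may be slow. In that time the alkoxide can add to the formyl group (hemiacetal formation followed by hydride transfer) or fragment back to 2 and acetylide. The released fluoride may also begin to strip silicon from the alkyne.
- Fallback: change the activating group from formyl to cyano. It sets out from 5. NH2OH·HCl and NaOAc give (E)-2-fluoro-4,6-dimethoxybenzaldehyde oxime F4, and Ac2O with heating dehydrates it to 2-fluoro-4,6-dimethoxybenzonitrile F5. Alkoxide 6 (from 4 and KH) displaces fluoride from this stronger and non-electrophilic acceptor to give 2-{[(1R,2R,5S)-6,6-dimethyl-2-[(trimethylsilyl)ethynyl]bicyclo[3.1.1]heptan-2-yl]oxy}-4,6-dimethoxybenzonitrile F6. i-Bu2AlH in toluene at −78 °C reduces the nitrile to the N-(diisobutylaluminio) aldimine F7, which mild aqueous acid hydrolyses, and the route is rejoined at 7.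

**Step 6.**
- What may go wrong: the Lewis acid binds the formyl oxygen and deactivates the ring, so the crowded C6' position may fail to react. Under more forcing conditions the C2–O1' bond could ionise and the pinane skeleton rearrange, and the C7' methyl ether may be partly lost by chelation-assisted cleavage.
- Fallback: reverse the polarity and use the arene as the nucleophile. It sets out from 13. LiN(Me)CH2CH2NMe2 in THF masks the aldehyde in the flask as the lithium α-amino alkoxide F8. n-BuLi then removes the C6' proton between the two methoxy groups to give the C6'-lithiated species F9. Addition of 3-methylbutanal and aqueous NH4Cl work-up gives (1R,2R,5S)-6'-(1-hydroxy-3-methylbutyl)-5',7'-dimethoxy-6,6-dimethyl-3',4'-dihydrospiro[bicyclo[3.1.1]heptane-2,2'-chromene]-8'-carbaldehyde F10 (either carbinol epimer). Dess–Martin periodinane oxidises it, and the route is rejoined at 15.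

**Step 7.**
- What may go wrong: once the first ether is cleaved, the phenoxide charge slows cleavage of the second. Prolonged heating with thiolate then exposes the aldehyde and the enolisable ketone to condensation side reactions.
- Fallback: change the order so that the ethers are cleaved before the ketone exists. It sets out from 13. NaSEt in DMF gives (1R,2R,5S)-5',7'-dihydroxy-6,6-dimethyl-3',4'-dihydrospiro[bicyclo[3.1.1]heptane-2,2'-chromene]-8'-carbaldehyde F11. A TiCl4-mediated ortho-acylation of the free phenol with 14 (CH2Cl2, 0 °C) then places the isovaleryl group on C6', the only open position and ortho to both hydroxyls, and the route is rejoined at 17.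

## Further compounds

F1 | step 4 | (1R,2R,5S)-2-ethynyl-6,6-dimethylbicyclo[3.1.1]heptan-2-ol | O[C@]1(C#C)CC[C@H]2C[C@@H]1C2(C)C
F2 | step 4 | (1R,2R,5S)-2-ethynyl-6,6-dimethylbicyclo[3.1.1]heptan-2-yl trifluoroacetate | O=C(O[C@]1(C#C)CC[C@H]2C[C@@H]1C2(C)C)C(F)(F)F
F3 | step 4 | 2-{[(1R,2S,5S)-2-ethynyl-6,6-dimethylbicyclo[3.1.1]heptan-2-yl]oxy}-4,6-dimethoxybenzaldehyde (C2 epimer of 8, oxygen anti to the CMe2 bridge) | O=Cc1c(OC)cc(OC)cc1O[C@@]1(C#C)CC[C@H]2C[C@@H]1C2(C)C
F4 | step 2 | (E)-2-fluoro-4,6-dimethoxybenzaldehyde oxime | O/N=C/c1c(F)cc(OC)cc1OC
F5 | step 2 | 2-fluoro-4,6-dimethoxybenzonitrile | N#Cc1c(F)cc(OC)cc1OC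
F6 | step 2 | 2-{[(1R,2R,5S)-6,6-dimethyl-2-[(trimethylsilyl)ethynyl]bicyclo[3.1.1]heptan-2-yl]oxy}-4,6-dimethoxybenzonitrile | N#Cc1c(OC)cc(OC)cc1O[C@]1(C#C[Si](C)(C)C)CC[C@H]2C[C@@H]1C2(C)C
F7 | step 2 | N-(diisobutylaluminio) aldimine of 7 | CC(C)C[Al](CC(C)C)N=Cc1c(OC)cc(OC)cc1O[C@]1(C#C[Si](C)(C)C)CC[C@H]2C[C@@H]1C2(C)C
F8 | step 6 | lithium α-amino alkoxide of 13 (adduct with LiN(Me)CH2CH2NMe2, aminal carbon undefined) | COc1cc(OC)c(C(O[Li])N(C)CCN(C)C)c2c1CC[C@@]1(CC[C@H]3C[C@@H]1C3(C)C)O2
F9 | step 6 | C6'-lithiated lithium α-amino alkoxide of 13 | COc1c([Li])c(OC)c(C(O[Li])N(C)CCN(C)C)c2c1CC[C@@]1(CC[C@H]3C[C@@H]1C3(C)C)O2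
F10 | step 6 | (1R,2R,5S)-6'-(1-hydroxy-3-methylbutyl)-5',7'-dimethoxy-6,6-dimethyl-3',4'-dihydrospiro[bicyclo[3.1.1]heptane-2,2'-chromene]-8'-carbaldehyde (carbinol centre undefined) | CC(C)CC(O)c1c(OC)c(C=O)c2c(c1OC)CC[C@@]1(CC[C@H]3C[C@@H]1C3(C)C)O2
F11 | step 7 | (1R,2R,5S)-5',7'-dihydroxy-6,6-dimethyl-3',4'-dihydrospiro[bicyclo[3.1.1]heptane-2,2'-chromene]-8'-carbaldehyde | Oc1cc(O)c(C=O)c2c1CC[C@@]1(CC[C@H]3C[C@@H]1C3(C)C)O2
A1 | alternative 1 | 5,7-dihydroxy-6-isovaleryl spiro[chroman-2,2'-pinane] | CC(C)CC(=O)c1c(O)cc2c(c1O)CC[C@@]1(CC[C@H]3C[C@@H]1C3(C)C)O2
A2 | alternative 1 | spiro 3,4-dihydropyrano[4,3-b]pyran-5-one carrying a 7-(4-methyl-2-oxopentyl) chain | CC(C)CC(=O)CC1=CC2=C(CC[C@@]3(CC[C@H]4C[C@@H]3C4(C)C)O2)C(=O)O1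
A3 | alternative 2 | 5,7-bis(benzyloxy)-6-isovaleryl spiro[chroman-2,2'-pinan]-4-one | CC(C)CC(=O)c1c(OCc2ccccc2)cc2c(c1OCc1ccccc1)C(=O)C[C@@]1(CC[C@H]3C[C@@H]1C3(C)C)O2
A4 | alternative 2 | 1-[3-acetyl-2,6-bis(benzyloxy)-4-hydroxyphenyl]-3-methylbutan-1-one | CC(C)CC(=O)c1c(OCc2ccccc2)cc(O)c(C(C)=O)c1OCc1ccccc1
A5 | alternative 3 | 7-ethoxy-5-hydroxy-6-isovaleryl spiro[chroman-2,2'-pinane] | CC(C)CC(=O)c1c(OCC)cc2c(c1O)CC[C@@]1(CC[C@H]3C[C@@H]1C3(C)C)O2
A6 | alternative 3 | methyl spiro 2-methyl-5,6-dihydro-4H-pyran-3-carboxylate (pyran C6 = pinane C2) | CC1=C(C(=O)OC)CC[C@@]2(CC[C@H]3C[C@@H]2C3(C)C)O1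
A7 | alternative 3 | silyl ketene acetal diene from A6 (exocyclic methylene, methoxy(trimethylsilyloxy)methylidene) | C=C1C(=C(OC)O[Si](C)(C)C)CC[C@@]2(CC[C@H]3C[C@@H]2C3(C)C)O1
A8 | alternative 3 | 1-ethoxy-5-methylhex-1-yn-3-one | CCOC#CC(=O)CC(C)C
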